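## Retrosynthetic overview

- Endgame: C15 is oxidised last. The C19 acetate and the axial 3-OH come from a C4 ester and a C3 ketone. C7=C8 comes from the ring-B C7 ketone (reduction, anti elimination). C5–H comes from hydrogenation of a C5=C6 enone, and the C18 methyl from C4-methylation of a vinylogous β-keto ester anion.
- Feature: ring A carries oxygen at C3, the one-carbon group C19 at C4 and the quaternary ring-fusion carbon C10 para to C3. Ring A is therefore read as a methyl salicylate whose para carbon becomes C10.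
- Key disconnection C9–C10: the salicylate phenoxide adds through C10 to C9 of an (E)-enone tethered at C5 (C6–C7(=O)–C8(CH3)=C9). This closes ring B onto the preformed ring A.
- The precursor is cut at C6–C7: laterally lithiated methyl 6-(methoxymethoxy)-2,3-dimethylbenzoate is acylated by an N-methoxy-N-methyl enamide made from (R)-citronellol (source of C13).
- Ring order: ring A (bought as the arene), then ring B (key step).

Key step: step 10

Remark on numbering: labdane numbering is used for all intermediates (ring A = C1–C5, C10; ring B = C5–C10; chain C11–C16; C17 on C8; C18 and C19 on C4; C20 on C10).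

Remark on the catalyst: the pseudo-enantiomer of the N-benzyl cinchona salt is chosen so that the ion pair favours the closure that gives (10S).

Remark on the endgame: C6–H of the key-step product lies between C7=O and the C5=C4(CO2Me)–C3=O unit and is strongly acidic. A C7 ketal followed by dissolving-metal reductive methylation is therefore not used; the C4 methyl is introduced through this vinylogous anion instead.

## Route

Step 1
Reactants: 1 methyl 2-hydroxy-6-methylbenzoate
Product: 2 methyl 3-bromo-6-hydroxy-2-methylbenzoate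
Conditions: NBS, MeCN, 0 °C to rt
Reagents that add atoms: N-bromosuccinimide, O=C1CCC(=O)N1Br
Why: Electrophilic aromatic bromination; the phenol directs para, the adjacent methyl reinforces that position and NBS in MeCN is para-selective, so bromine should enter at the future C10.

Step 2
Reactants: 2 methyl 3-bromo-6-hydroxy-2-methylbenzoate
Product: 3 methyl 3-bromo-6-(methoxymethoxy)-2-methylbenzoate
Conditions: NaH, MOMCl, DMF, 0 °C
Reagents that add atoms: chloromethyl methyl ether, COCCl
Why: O-Alkylation of the sodium phenoxide (Williamson-type acetal formation) masks the acidic OH as a MOM ether that is inert to the amide base of step 8.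

Step 3
Reactants: 3 methyl 3-bromo-6-(methoxymethoxy)-2-methylbenzoate
Product: 4 methyl 6-(methoxymethoxy)-2,3-dimethylbenzoate
Conditions: MeB(OH)2, PdCl2(dppf) (5 mol%), K2CO3, dioxane/H2O, 90 °C
Reagents that add atoms: methylboronic acid, CB(O)O
Why: Suzuki–Miyaura cross-coupling of the aryl bromide installs the C20 methyl; the hindered benzoate and the MOM ether tolerate aqueous carbonate.

Step 4
Reactants: 5 (R)-citronellol
Product: 6 (3R)-3,7-dimethyl-1-(triisopropylsilyloxy)oct-6-ene
Conditions: TIPSCl, imidazole, DMF, rt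
Reagents that add atoms: chlorotriisopropylsilane, CC(C)[Si](Cl)(C(C)C)C(C)C
Why: Silylation of the primary alcohol (future C15) gives a TIPS ether that survives ozone, amide base, cold acid and hydride reagents; C13 is untouched.

Step 5
Reactants: 6 (3R)-3,7-dimethyl-1-(triisopropylsilyloxy)oct-6-ene
Product: 8 (4R)-4-methyl-6-(triisopropylsilyloxy)hexanal, via ozonide 7 (not isolated)
Conditions: O3, CH2Cl2, −78 °C; then PPh3, −78 °C to rt
Reagents that add atoms: ozone, [O-][O+]=O
Why: Ozonolysis with reductive work-up cleaves acetone from the trisubstituted alkene and leaves the C9 aldehyde; the C13 stereocentre is not enolisable.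

Step 6
Reactants: 8 (4R)-4-methyl-6-(triisopropylsilyloxy)hexanal
Product: 9 ethyl (2E,6R)-2,6-dimethyl-8-(triisopropylsilyloxy)oct-2-enoate
Conditions: Ph3P=C(CH3)CO2Et, CH2Cl2, 40 °C
Reagents that add atoms: ethyl 2-(triphenylphosphoranylidene)propanoate, CCOC(=O)C(C)=P(c1ccccc1)(c1ccccc1)c1ccccc1
Why: Wittig olefination with a stabilised α-methyl ylide should give the (E)-trisubstituted enoate (C7–C8=C9).

Step 7
Reactants: 9 ethyl (2E,6R)-2,6-dimethyl-8-(triisopropylsilyloxy)oct-2-enoate
Product: 10 (2E,6R)-N-methoxy-N,2,6-trimethyl-8-(triisopropylsilyloxy)oct-2-enamide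
Conditions: MeNH(OMe)·HCl, i-PrMgCl, THF, −20 °C to 0 °C
Reagents that add atoms: N,O-dimethylhydroxylamine hydrochloride, CNOC.Cl
Why: Aminolysis of the ester by the chloromagnesium amide of N,O-dimethylhydroxylamine (Weinreb amide formation); the α-methyl group disfavours conjugate addition of the amide.

Step 8
Reactants: 4 methyl 6-(methoxymethoxy)-2,3-dimethylbenzoate; 10 (2E,6R)-N-methoxy-N,2,6-trimethyl-8-(triisopropylsilyloxy)oct-2-enamide
Product: 13 methyl 2-[(3E,7R)-3,7-dimethyl-2-oxo-9-(triisopropylsilyloxy)non-3-en-1-yl]-6-(methoxymethoxy)-3-methylbenzoate, via lithiated toluate 11 (not isolated), via tetrahedral lithium adduct 12 (not isolated)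
Conditions: LiN(i-Pr)2 (1.2 equiv), THF, −78 °C; then 10, −78 °C; aq. NH4Cl
Reagents that add atoms: none
Why: Lateral lithiation of the o-toluate (only the methyl ortho to the ester is acidified) gives a benzylic anion that acylates the Weinreb amide by 1,2-addition to form C6–C7, the chelated adduct preventing a second addition; this acylation is known for toluate anions with α,β-unsaturated N-methoxy-N-methyl amides, and the α-methyl group further disfavours 1,4-addition.

Step 9
Reactants: 13 methyl 2-[(3E,7R)-3,7-dimethyl-2-oxo-9-(triisopropylsilyloxy)non-3-en-1-yl]-6-(methoxymethoxy)-3-methylbenzoate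
Product: 14 methyl 2-[(3E,7R)-3,7-dimethyl-2-oxo-9-(triisopropylsilyloxy)non-3-en-1-yl]-6-hydroxy-3-methylbenzoate
Conditions: TFA, CH2Cl2, 0 °C; aq. NaHCO3
Reagents that add atoms: none
Why: Acid-catalysed cleavage of the aryl MOM acetal, fast for a salicylate-type ether, frees the phenol while the primary TIPS ether and the enone should survive brief cold TFA.

Step 10
Reactants: 14 methyl 2-[(3E,7R)-3,7-dimethyl-2-oxo-9-(triisopropylsilyloxy)non-3-en-1-yl]-6-hydroxy-3-methylbenzoate
Product: 17 methyl (8R,9R,10S,13R)-3,7-dioxo-15-(triisopropylsilyloxy)-18-norlabda-1,4-dien-19-oate, via ring-closed C7 enolate 15 (not isolated), via C6 dienolate 16 (not isolated)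
Conditions: Cs2CO3 (1.5 equiv), N-benzylcinchonidinium or N-benzylcinchoninium bromide (10 mol%, salt that gives 10S fixed by trying each), toluene (0.05 M), 0 °C to rt; then AcOH
Reagents that add atoms: none
Why: Proposed new method: Cs2CO3 forms the salicylate phenoxide, which enters toluene as its ion pair with the chiral N-benzyl cinchona cation and adds through the para carbon C10 to C9 of the tethered s-trans (E)-enone, closing ring B in a 6-endo-trig mode to the C7 enolate 15; the closest known reaction types are base-mediated intramolecular dearomative para-alkylations and para-Michael additions of phenols that give 4,4-disubstituted cyclohexa-2,5-dienones, and the 6-endo oxa-Michael closure of 2′-hydroxychalcones, here transferred to the para carbon with a chiral ammonium counter-ion. C10 (S) is set by the face of the phenoxide that the chiral cation leaves open, and this is the only element that relates the new ring stereocentres to C13. C9 (R) follows from C10 through a chair-like transition state in which C8 lies on the C6 side and the C11 chain of the (E)-enone points away from ring A (equatorial, cis to the C10 methyl) while H9 sits over the ring; C8 (R) results from protonation under equilibrating conditions, which leaves its methyl equatorial and free of a 1,3-diaxial contact with the C10 methyl. The step needs para rather than ortho (C4) attack and must not revert: both closures are reversible, but only the para adduct is a cross-conjugated dienone whose C6–H lies between C7=O and the C5=C4(CO2Me)–C3=O unit, so Cs2CO3 should drain it as the vinylogous enolate 16, which cannot undergo retro-Michael cleavage without becoming a dianion; AcOH then returns 17. The trisubstituted enone is a slow acceptor, so the mixture is given time at room temperature before any heating.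

Step 11
Reactants: 17 methyl (8R,9R,10S,13R)-3,7-dioxo-15-(triisopropylsilyloxy)-18-norlabda-1,4-dien-19-oate
Product: 18 methyl (8R,9R,10S,13R)-3,7-dioxo-15-(triisopropylsilyloxy)-18-norlabd-4-en-19-oate
Conditions: H2 (1 atm), RhCl(PPh3)3 (10 mol%), toluene/EtOH, rt
Reagents that add atoms: none
Why: Homogeneous hydrogenation with RhCl(PPh3)3 reduces only the cis-disubstituted C1=C2 of the cross-conjugated dienone (the tetrasubstituted C4=C5 is inert), which removes the aromatisation-driven retro-Michael pathway and gives ring A a half-chair with the C10 methyl axial.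

Step 12
Reactants: 18 methyl (8R,9R,10S,13R)-3,7-dioxo-15-(triisopropylsilyloxy)-18-norlabd-4-en-19-oate
Product: 20 methyl (4S,8R,9R,10S,13R)-3,7-dioxo-15-(triisopropylsilyloxy)labd-5-en-19-oate, via potassium dienolate 19 (not isolated)
Conditions: K2CO3, MeI, acetone, rt to 40 °C
Reagents that add atoms: iodomethane, CI
Why: Deconjugative α-alkylation of a vinylogous β-keto ester anion: carbonate removes the C6 proton, the charge sits mainly on C4 between the ketone and the ester, and MeI should enter there anti to the axial C10 methyl (as in methylations of 4-alkoxycarbonyl-3-oxo-octalone dienolates), setting C4 (S, ester cis to C20) and moving the alkene to C5=C6 in conjugation with C7=O.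

Step 13
Reactants: 20 methyl (4S,8R,9R,10S,13R)-3,7-dioxo-15-(triisopropylsilyloxy)labd-5-en-19-oate
Product: 21 methyl (4S,5S,8R,9R,10S,13R)-3,7-dioxo-15-(triisopropylsilyloxy)labdan-19-oate
Conditions: H2 (3 atm), 10% Pd/C, EtOAc, rt
Reagents that add atoms: none
Why: Heterogeneous hydrogenation of the enone C5=C6 from the face opposite the axial C10 methyl and the axial C19 ester should give the trans ring fusion (5S), as for 5-ene steroids.

Step 14
Reactants: 21 methyl (4S,5S,8R,9R,10S,13R)-3,7-dioxo-15-(triisopropylsilyloxy)labdan-19-oate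
Product: 22 methyl (4S,5S,7S,8R,9R,10S,13R)-7-hydroxy-3-oxo-15-(triisopropylsilyloxy)labdan-19-oate
Conditions: LiBH(s-Bu)3 (1.1 equiv), THF, −78 °C; then H2O
Reagents that add atoms: none
Why: Chemo- and stereoselective ketone reduction by a bulky hydride: the C7 ketone is far less hindered than the neopentyl C3 ketone, and equatorial attack gives the axial 7-alcohol (7S) needed for anti elimination.

Step 15
Reactants: 22 methyl (4S,5S,7S,8R,9R,10S,13R)-7-hydroxy-3-oxo-15-(triisopropylsilyloxy)labdan-19-oate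
Product: 24 methyl (4S,5S,9R,10S,13R)-3-oxo-15-(triisopropylsilyloxy)labd-7-en-19-oate, via 7-dichlorophosphate 23 (not isolated)
Conditions: POCl3, pyridine, 0 °C to 60 °C
Reagents that add atoms: none
Why: E2 dehydration through the dichlorophosphate: the axial C7 leaving group is anti-periplanar to the axial tertiary H8, so Zaitsev elimination away from the ring fusion should give the trisubstituted C7=C8 alkene and remove the C8 stereocentre.

Step 16
Reactants: 24 methyl (4S,5S,9R,10S,13R)-3-oxo-15-(triisopropylsilyloxy)labd-7-en-19-oate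
Product: 25 methyl (3S,4S,5S,9R,10S,13R)-3-hydroxy-15-(triisopropylsilyloxy)labd-7-en-19-oate
Conditions: LiBH(s-Bu)3 (3 equiv), THF, −78 °C to 0 °C; then H2O
Reagents that add atoms: none
Why: Reduction of the hindered C3 ketone by a bulky hydride from the equatorial direction gives the axial alcohol (3S, trans to C19), the usual outcome for 4,4-disubstituted 3-oxo-decalins; the ester is not reduced at 0 °C.

Step 17
Reactants: 25 methyl (3S,4S,5S,9R,10S,13R)-3-hydroxy-15-(triisopropylsilyloxy)labd-7-en-19-oate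
Product: 26 (3S,4R,5S,9R,10S,13R)-15-(triisopropylsilyloxy)labd-7-ene-3,19-diol
Conditions: LiAlH4, THF, 0 °C to rt; then H2O
Reagents that add atoms: none
Why: LiAlH4 reduction of the hindered ester to the primary C19 alcohol; the alkene, the TIPS ether and all stereocentres are unaffected.

Step 18
Reactants: 26 (3S,4R,5S,9R,10S,13R)-15-(triisopropylsilyloxy)labd-7-ene-3,19-diol
Product: 27 (3S,4R,5S,9R,10S,13R)-3-hydroxy-15-(triisopropylsilyloxy)labd-7-en-19-yl acetate
Conditions: Ac2O (1.1 equiv), pyridine, CH2Cl2, 0 °C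
Reagents that add atoms: acetic anhydride, CC(=O)OC(C)=O
Why: Selective acylation of the primary alcohol over the axial secondary alcohol next to the quaternary C4; the two oxygens are anti across C3–C4, so the acetyl group should not migrate.

Step 19
Reactants: 27 (3S,4R,5S,9R,10S,13R)-3-hydroxy-15-(triisopropylsilyloxy)labd-7-en-19-yl acetate
Product: 28 (3S,4R,5S,9R,10S,13R)-3,15-dihydroxylabd-7-en-19-yl acetate
Conditions: HF·pyridine, pyridine/THF, 0 °C to rt
Reagents that add atoms: none
Why: Fluoride-mediated cleavage of the Si–O bond under buffered conditions that leave the acetate and the trisubstituted alkene intact.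

Step 20
Reactants: 28 (3S,4R,5S,9R,10S,13R)-3,15-dihydroxylabd-7-en-19-yl acetate
Product: 30 (3S,4R,5S,9R,10S,13R)-19-acetoxy-3-hydroxylabd-7-en-15-oic acid, via aldehyde 29 (not isolated)
Conditions: TEMPO (20 mol%), PhI(OAc)2 (2.5 equiv), MeCN/H2O, rt
Reagents that add atoms: water, O
Why: Oxoammonium (TEMPO) oxidation with PhI(OAc)2 in aqueous MeCN takes the unhindered primary alcohol through the aldehyde hydrate to the acid, while the hindered axial secondary alcohol and the alkene should not be oxidised.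

## Compound list

1 | methyl 2-hydroxy-6-methylbenzoate | COC(=O)c1c(C)cccc1O | starting material
2 | methyl 3-bromo-6-hydroxy-2-methylbenzoate | COC(=O)c1c(C)c(Br)ccc1O | intermediate
3 | methyl 3-bromo-6-(methoxymethoxy)-2-methylbenzoate | COCOc1ccc(Br)c(C)c1C(=O)OC | intermediate
4 | methyl 6-(methoxymethoxy)-2,3-dimethylbenzoate | COCOc1ccc(C)c(C)c1C(=O)OC | intermediate
5 | (R)-citronellol | CC(C)=CCC[C@@H](C)CCO | starting material
6 | (3R)-3,7-dimethyl-1-(triisopropylsilyloxy)oct-6-ene | CC(C)=CCC[C@@H](C)CCO[Si](C(C)C)(C(C)C)C(C)C | intermediate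
7 | ozonide of 6: 3,3-dimethyl-5-[(3R)-3-methyl-5-(triisopropylsilyloxy)pentyl]-1,2,4-trioxolane | CC1(C)OOC(CC[C@@H](C)CCO[Si](C(C)C)(C(C)C)C(C)C)O1 | intermediate
8 | (4R)-4-methyl-6-(triisopropylsilyloxy)hexanal | O=CCC[C@@H](C)CCO[Si](C(C)C)(C(C)C)C(C)C | intermediate
9 | ethyl (2E,6R)-2,6-dimethyl-8-(triisopropylsilyloxy)oct-2-enoate | CCOC(=O)/C(C)=C/CC[C@@H](C)CCO[Si](C(C)C)(C(C)C)C(C)C | intermediate
10 | (2E,6R)-N-methoxy-N,2,6-trimethyl-8-(triisopropylsilyloxy)oct-2-enamide | CON(C)C(=O)/C(C)=C/CC[C@@H](C)CCO[Si](C(C)C)(C(C)C)C(C)C | intermediate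
11 | [2-(methoxycarbonyl)-3-(methoxymethoxy)-6-methylphenyl]methyllithium (lithiated toluate) | [Li]Cc1c(C)ccc(OCOC)c1C(=O)OC | intermediate
12 | lithium alkoxide of the C7 N-methoxy-N-methyl hemiaminal (tetrahedral adduct of 11 and 10) | COCOc1ccc(C)c(CC(O[Li])(N(C)OC)/C(C)=C/CC[C@@H](C)CCO[Si](C(C)C)(C(C)C)C(C)C)c1C(=O)OC | intermediate
13 | methyl 2-[(3E,7R)-3,7-dimethyl-2-oxo-9-(triisopropylsilyloxy)non-3-en-1-yl]-6-(methoxymethoxy)-3-methylbenzoate | COCOc1ccc(C)c(CC(=O)/C(C)=C/CC[C@@H](C)CCO[Si](C(C)C)(C(C)C)C(C)C)c1C(=O)OC | intermediate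
14 | methyl 2-[(3E,7R)-3,7-dimethyl-2-oxo-9-(triisopropylsilyloxy)non-3-en-1-yl]-6-hydroxy-3-methylbenzoate | COC(=O)c1c(CC(=O)/C(C)=C/CC[C@@H](C)CCO[Si](C(C)C)(C(C)C)C(C)C)c(C)ccc1O | intermediate
15 | cesium C7 enolate of 17 (C7=C8, closure product before protonation at C8) | COC(=O)C1=C2CC([O-])=C(C)[C@@H](CC[C@@H](C)CCO[Si](C(C)C)(C(C)C)C(C)C)[C@]2(C)C=CC1=O.[Cs+] | intermediate
16 | cesium C6 dienolate of 17 (C6 deprotonated, C6=C7–O−) | COC(=O)C1=C2C=C([O-])[C@H](C)[C@@H](CC[C@@H](C)CCO[Si](C(C)C)(C(C)C)C(C)C)[C@]2(C)C=CC1=O.[Cs+] | intermediate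
17 | methyl (8R,9R,10S,13R)-3,7-dioxo-15-(triisopropylsilyloxy)-18-norlabda-1,4-dien-19-oate | COC(=O)C1=C2CC(=O)[C@H](C)[C@@H](CC[C@@H](C)CCO[Si](C(C)C)(C(C)C)C(C)C)[C@]2(C)C=CC1=O | intermediate
18 | methyl (8R,9R,10S,13R)-3,7-dioxo-15-(triisopropylsilyloxy)-18-norlabd-4-en-19-oate | COC(=O)C1=C2CC(=O)[C@H](C)[C@@H](CC[C@@H](C)CCO[Si](C(C)C)(C(C)C)C(C)C)[C@]2(C)CCC1=O | intermediate
19 | potassium C6 dienolate of 18 | COC(=O)C1=C2C=C([O-])[C@H](C)[C@@H](CC[C@@H](C)CCO[Si](C(C)C)(C(C)C)C(C)C)[C@]2(C)CCC1=O.[K+] | intermediate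
20 | methyl (4S,8R,9R,10S,13R)-3,7-dioxo-15-(triisopropylsilyloxy)labd-5-en-19-oate | COC(=O)[C@@]1(C)C2=CC(=O)[C@H](C)[C@@H](CC[C@@H](C)CCO[Si](C(C)C)(C(C)C)C(C)C)[C@]2(C)CCC1=O | intermediate
21 | methyl (4S,5S,8R,9R,10S,13R)-3,7-dioxo-15-(triisopropylsilyloxy)labdan-19-oate | COC(=O)[C@@]1(C)[C@H]2CC(=O)[C@H](C)[C@@H](CC[C@@H](C)CCO[Si](C(C)C)(C(C)C)C(C)C)[C@]2(C)CCC1=O | intermediate
22 | methyl (4S,5S,7S,8R,9R,10S,13R)-7-hydroxy-3-oxo-15-(triisopropylsilyloxy)labdan-19-oate | COC(=O)[C@@]1(C)[C@H]2C[C@H](O)[C@H](C)[C@@H](CC[C@@H](C)CCO[Si](C(C)C)(C(C)C)C(C)C)[C@]2(C)CCC1=O | intermediate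
23 | 7-O-dichlorophosphate of 22 | COC(=O)[C@@]1(C)[C@H]2C[C@H](OP(=O)(Cl)Cl)[C@H](C)[C@@H](CC[C@@H](C)CCO[Si](C(C)C)(C(C)C)C(C)C)[C@]2(C)CCC1=O | intermediate
24 | methyl (4S,5S,9R,10S,13R)-3-oxo-15-(triisopropylsilyloxy)labd-7-en-19-oate | COC(=O)[C@@]1(C)[C@H]2CC=C(C)[C@@H](CC[C@@H](C)CCO[Si](C(C)C)(C(C)C)C(C)C)[C@]2(C)CCC1=O | intermediate
25 | methyl (3S,4S,5S,9R,10S,13R)-3-hydroxy-15-(triisopropylsilyloxy)labd-7-en-19-oate | COC(=O)[C@@]1(C)[C@H]2CC=C(C)[C@@H](CC[C@@H](C)CCO[Si](C(C)C)(C(C)C)C(C)C)[C@]2(C)CC[C@@H]1O | intermediate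
26 | (3S,4R,5S,9R,10S,13R)-15-(triisopropylsilyloxy)labd-7-ene-3,19-diol | OC[C@@]1(C)[C@H]2CC=C(C)[C@@H](CC[C@@H](C)CCO[Si](C(C)C)(C(C)C)C(C)C)[C@]2(C)CC[C@@H]1O | intermediate
27 | (3S,4R,5S,9R,10S,13R)-3-hydroxy-15-(triisopropylsilyloxy)labd-7-en-19-yl acetate | CC(=O)OC[C@@]1(C)[C@H]2CC=C(C)[C@@H](CC[C@@H](C)CCO[Si](C(C)C)(C(C)C)C(C)C)[C@]2(C)CC[C@@H]1O | intermediate
28 | (3S,4R,5S,9R,10S,13R)-3,15-dihydroxylabd-7-en-19-yl acetate | CC(=O)OC[C@@]1(C)[C@H]2CC=C(C)[C@@H](CC[C@@H](C)CCO)[C@]2(C)CC[C@@H]1O | intermediate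
29 | (3S,4R,5S,9R,10S,13R)-3-hydroxy-15-oxolabd-7-en-19-yl acetate | CC(=O)OC[C@@]1(C)[C@H]2CC=C(C)[C@@H](CC[C@@H](C)CC=O)[C@]2(C)CC[C@@H]1O | intermediate
30 | (3S,4R,5S,9R,10S,13R)-19-acetoxy-3-hydroxylabd-7-en-15-oic acid (CNP0218903.1) | CC(=O)OC[C@@]1(C)[C@H]2CC=C(C)[C@@H](CC[C@@H](C)CC(=O)O)[C@]2(C)CC[C@@H]1O | target

## Step count and risks

Total step count: 20 steps. Longest linear sequence: 17 steps (steps 4–20, from (R)-citronellol).

Steps most likely to fail:

1. Step 10 (dearomative para-Michael closure). The closure may stall or revert, because the trisubstituted enone is a weak acceptor and dearomatisation is close to thermoneutral. Ring closure through the ester-bearing ortho carbon may compete. The ion pair may discriminate poorly between the two faces at C10. The benzylic keto ester may enol-lactonise to an isocoumarin. Fallback (known chemistry: phenoxide para-C-alkylation by intramolecular SN2 displacement instead of conjugate addition; sets out from aldehyde 8 and benzoate 4, returns at 17): the dibutylboron enolate of (R)-4-benzyl-3-propionyloxazolidin-2-one (Bu2BOTf, i-Pr2NEt) adds to 8 to give the Evans syn-aldol adduct F1, which fixes C8 and C9. AlMe3/MeNH(OMe)·HCl converts it into the N-methoxy-N-methyl amide F2. Its magnesium alkoxide (i-PrMgCl) is acylated by lithiated 4 (compound 11, LiN(i-Pr)2, −78 °C) to the β-hydroxy ketone F3. TMSOCH2CH2OTMS/TMSOTf, then K2CO3/MeOH, gives the C7 dioxolane F4, which blocks β-elimination. MsCl/Et3N gives the C9 mesylate F5. TMSOTf/2,2′-bipyridyl, then water, frees the phenol F6. KOt-Bu in t-BuOH/THF closes ring B by attack of C10 on C9 with inversion, giving the dienone ketal F7; (9R) comes from the aldol centre and (10S) from the same chair-like closure. PPTS in wet acetone releases 17.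

2. Step 15 (dehydration). Elimination may run toward C6 and give the 6-ene, or chloride may substitute at C7. Fallback (carbene 1,2-hydrogen shift instead of E2; sets out from diketone 21, returns at 24): TsNHNH2 condenses only with the unhindered C7 ketone to give the tosylhydrazone F8. Its sodium salt (NaH) is heated in diglyme (aprotic Bamford–Stevens reaction), and the C7 carbene should take the tertiary C8 hydrogen to give 24.

3. Step 8 (acylation of the toluate anion). The benzylic anion may add in conjugate fashion to the enamide, deprotonate it at the γ-position, or condense with its own ester. Fallback (acyl chloride as a harder acyl donor; sets out from ester 9 and benzoate 4, returns at 13): LiOH hydrolysis of 9 gives the acid F9. 1-Chloro-N,N,2-trimethylprop-1-en-1-amine converts it under neutral conditions into the acid chloride F10. F10 is added at −78 °C to two equivalents of lithiated 4 (the second equivalent is consumed by the acidic C6–H of the product), which gives 13 after NH4Cl.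

## Further compounds

F1 | step 10 | (R)-4-benzyl-3-[(2R,3S,6R)-3-hydroxy-2,6-dimethyl-8-(triisopropylsilyloxy)octanoyl]oxazolidin-2-one | O=C1OC[C@@H](Cc2ccccc2)N1C(=O)[C@H](C)[C@@H](O)CC[C@@H](C)CCO[Si](C(C)C)(C(C)C)C(C)C
F2 | step 10 | (2R,3S,6R)-3-hydroxy-N-methoxy-N,2,6-trimethyl-8-(triisopropylsilyloxy)octanamide | CON(C)C(=O)[C@H](C)[C@@H](O)CC[C@@H](C)CCO[Si](C(C)C)(C(C)C)C(C)C
F3 | step 10 | methyl 2-[(3R,4S,7R)-4-hydroxy-3,7-dimethyl-2-oxo-9-(triisopropylsilyloxy)nonyl]-6-(methoxymethoxy)-3-methylbenzoate | COCOc1ccc(C)c(CC(=O)[C@H](C)[C@@H](O)CC[C@@H](C)CCO[Si](C(C)C)(C(C)C)C(C)C)c1C(=O)OC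
F4 | step 10 | C7 ethylene ketal of F3 | COCOc1ccc(C)c(CC2(OCCO2)[C@H](C)[C@@H](O)CC[C@@H](C)CCO[Si](C(C)C)(C(C)C)C(C)C)c1C(=O)OC
F5 | step 10 | C9 methanesulfonate of F4 | COCOc1ccc(C)c(CC2(OCCO2)[C@H](C)[C@@H](OS(C)(=O)=O)CC[C@@H](C)CCO[Si](C(C)C)(C(C)C)C(C)C)c1C(=O)OC
F6 | step 10 | free phenol of F5 | COC(=O)c1c(CC2(OCCO2)[C@H](C)[C@@H](OS(C)(=O)=O)CC[C@@H](C)CCO[Si](C(C)C)(C(C)C)C(C)C)c(C)ccc1O
F7 | step 10 | C7 ethylene ketal of 17 | COC(=O)C1=C2CC3(OCCO3)[C@H](C)[C@@H](CC[C@@H](C)CCO[Si](C(C)C)(C(C)C)C(C)C)[C@]2(C)C=CC1=O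
F8 | step 15 | C7 tosylhydrazone of 21 | COC(=O)[C@@]1(C)[C@H]2CC(=NNS(=O)(=O)c3ccc(C)cc3)[C@H](C)[C@@H](CC[C@@H](C)CCO[Si](C(C)C)(C(C)C)C(C)C)[C@]2(C)CCC1=O
F9 | step 8 | (2E,6R)-2,6-dimethyl-8-(triisopropylsilyloxy)oct-2-enoic acid | OC(=O)/C(C)=C/CC[C@@H](C)CCO[Si](C(C)C)(C(C)C)C(C)C
F10 | step 8 | (2E,6R)-2,6-dimethyl-8-(triisopropylsilyloxy)oct-2-enoyl chloride | ClC(=O)/C(C)=C/CC[C@@H](C)CCO[Si](C(C)C)(C(C)C)C(C)C
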